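## Retrosynthetic overview

1. The only ring, the 42-membered lactone, is closed last at C21–C22 by a Ni-mediated reductive radical coupling of the Z-alkenyl iodide (C21) with the primary iodide (C22) of a seco ester.
2. C18–C19 (carrying the Z-iodoalkene): Ipc2B syn-aldol of the C17 ethyl ketone with (Z)-3-iodoacrolein, then 1,3-anti reduction. C3–C4: Sonogashira coupling of a Z-iodoalkene with the C41 propiolate; one semi-hydrogenation sets 2Z and 38Z.
3. The C5–C18 polyol ketone and the C22–C37 triol chain are each made by one five-component dithiane/epichlorohydrin linchpin coupling (C9 and C13 by hydroxyl-directed reduction; Raney Ni for the 1,5-triol).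
4. C37–C38 by acetylide alkylation; C38–C50 from propylene oxide by hydroformylation, Brown Z-crotylation and Brown allenylboration.

Assumption: atoms are numbered C1 (lactone carbonyl) to C50 along the chain (methyls on C4, C18, C42; lactone oxygen on C41). Where a name gives no descriptor, the centres have the spatial arrangement of the target (7S,9R,11S,13R,15S,17R,18R,19R,23R,27R,31R,41S,42S,43R,49R; 2Z,4Z,20Z,38Z). Lithio derivatives made by simple deprotonation and the fleeting Brook-rearranged carbanions are given in the Conditions and Why lines; intermediates that accumulate in the flask are numbered.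

## Route

Step 1
Reactants: 1 1,3-dithiane
Product: 2 2-(tert-butyldimethylsilyl)-1,3-dithiane
Conditions: nBuLi, THF, −30 °C; TBSCl, −78 → 25 °C
Reagents that add atoms: TBSCl, CC(C)(C)[Si](C)(C)Cl
Why: Corey–Seebach lithiation of the dithiane and C-silylation give the linchpin used in steps 4 and 18.

Step 2
Reactants: 3 (S)-epichlorohydrin; 4 vinylmagnesium bromide
Product: 6 (S)-2-allyloxirane, via chlorohydrin 5 (not isolated)
Conditions: CuI (10 mol%), THF, −40 °C; then NaOH (aq), 25 °C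
Reagents that add atoms: none
Why: Cu-catalysed Grignard opening of the epoxide at its CH2 followed by Williamson ring closure of the chlorohydrin; C7 is carried over untouched from 3.

Step 3
Reactants: 1 1,3-dithiane; 7 iodoethane; 8 (R)-epichlorohydrin
Product: 11 (R)-2-ethyl-2-(oxiran-2-ylmethyl)-1,3-dithiane, via 2-ethyl-1,3-dithiane 9 (not isolated), via chlorohydrin alkoxide 10 (not isolated)
Conditions: nBuLi, THF, −30 °C; 7, −78 → 0 °C; nBuLi, −30 °C; 8, −78 → 25 °C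
Reagents that add atoms: none
Why: Two Corey–Seebach alkylations in one pot; the second anion opens 8 at the epoxide CH2 and the alkoxide displaces chloride, so C15 keeps the configuration of 8.

Step 4
Reactants: 2 2-(tert-butyldimethylsilyl)-1,3-dithiane (two equivalents); 11 (R)-2-ethyl-2-(oxiran-2-ylmethyl)-1,3-dithiane; 8 (R)-epichlorohydrin; 6 (S)-2-allyloxirane
Product: 16 C5–C18 tris-dithiane alcohol, via arm-B lithium alkoxide 12 (not isolated), via chlorohydrin alkoxide 13 (not isolated), via C10–C11 epoxide 14 (not isolated), via arm-A lithium alkoxide 15 (not isolated)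
Conditions: 2, tBuLi, Et2O, −78 → −45 °C; 11, −25 °C; HMPA, 8, −78 → 0 °C; then adduct of lithiated 2 and 6 (second flask, Et2O) by cannula, −78 → 25 °C
Reagents that add atoms: none
Why: Multicomponent dithiane linchpin coupling (epoxide opening, HMPA-triggered 1,4-Brook rearrangement, alkylation), run as the sequential one-pot form of the known symmetrical epichlorohydrin five-component coupling; C7, C11 and C15 come unchanged from 6, 8 and 11.

Step 5
Reactants: 16 C5–C18 tris-dithiane alcohol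
Product: 17 C5–C18 9,13,17-triketone
Conditions: MeI, CaCO3, MeCN/H2O (9:1), 45 °C
Reagents that add atoms: water, O
Why: S-methylation and buffered hydrolysis unmask all three dithianes; the neutral medium spares the β-hydroxy ketone and the terminal alkene.

Step 6
Reactants: 17 C5–C18 9,13,17-triketone
Product: 18 C5–C18 9,11,13-triol 17-ketone
Conditions: Me4NBH(OAc)3, MeCN/AcOH (1:1), −30 °C
Reagents that add atoms: none
Why: Evans–Saksena reduction: hydride is delivered intramolecularly from the alkoxyborohydride of the 11-OH, giving the 1,3-anti carbinols at C9 and C13; the C17 ketone has no free β-hydroxyl and is left.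

Step 7
Reactants: 18 C5–C18 9,11,13-triol 17-ketone
Product: 19 C5–C18 pentakis-TBS ether ketone
Conditions: TBSOTf, 2,6-lutidine, CH2Cl2, −78 → 0 °C
Reagents that add atoms: TBSOTf, CC(C)(C)[Si](C)(C)OS(=O)(=O)C(F)(F)F
Why: Silyl ether formation traps the open-chain triol; the hindered ketone is not enolised by 2,6-lutidine at this temperature.

Step 8
Reactants: 19 C5–C18 pentakis-TBS ether ketone
Product: 20 C5 aldehyde
Conditions: O3, CH2Cl2, −78 °C; PPh3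
Reagents that add atoms: ozone, [O-][O+]=O
Why: Ozonolysis of the only alkene with reductive work-up gives the β-silyloxy aldehyde.

Step 9
Reactants: 20 C5 aldehyde
Product: 21 (Z)-4-iodo C4–C18 alkene ketone
Conditions: EtPPh3I, nBuLi, THF, 25 °C; I2, −78 °C; NaN(SiMe3)2, −20 °C; 20, −78 °C
Reagents that add atoms: ethyltriphenylphosphonium iodide, CC[P+](c1ccccc1)(c1ccccc1)c1ccccc1.[I-]; iodine, II
Why: Stork–Zhao-type Wittig olefination with the α-iodoethylidene ylide gives the (Z)-2-iodoalkene (iodine cis to C6) under kinetic control; the aldehyde reacts well before the hindered ketone at −78 °C.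

Step 10
Reactants: 22 (R)-propylene oxide; 23 but-3-enylmagnesium bromide
Product: 24 (R)-hept-6-en-2-ol
Conditions: CuI (5 mol%), THF, −30 → 0 °C
Reagents that add atoms: none
Why: Cu-catalysed Grignard opening at the epoxide CH2; C49 comes unchanged from 22.

Step 11
Reactants: 24 (R)-hept-6-en-2-ol
Product: 25 (R)-tert-butyl(hept-6-en-2-yloxy)dimethylsilane
Conditions: TBSCl, imidazole, DMF, 25 °C
Reagents that add atoms: TBSCl, CC(C)(C)[Si](C)(C)Cl
Why: Standard silyl protection of the secondary alcohol.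

Step 12
Reactants: 25 (R)-tert-butyl(hept-6-en-2-yloxy)dimethylsilane
Product: 26 (R)-7-[(tert-butyldimethylsilyl)oxy]octanal
Conditions: Rh(acac)(CO)2 (0.5 mol%), Xantphos, CO/H2 (1:1, 10 bar), toluene, 80 °C
Reagents that add atoms: carbon monoxide, [C-]#[O+]
Why: Linear-selective Rh/Xantphos hydroformylation adds C43 as the aldehyde carbon.

Step 13
Reactants: 26 (R)-7-[(tert-butyldimethylsilyl)oxy]octanal; 27 (Z)-but-2-ene
Product: 29 (3R,4R,10R)-10-[(tert-butyldimethylsilyl)oxy]-3-methylundec-1-en-4-ol, via (Z)-crotyl-Ipc2-borane 28 (not isolated)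
Conditions: 27, KOtBu, nBuLi, THF, −78 → −45 °C; (−)-Ipc2BOMe, −78 °C; BF3·OEt2; 26, −78 °C; NaOH, H2O2
Reagents that add atoms: none
Why: Brown crotylboration through a chair Zimmerman–Traxler transition state: the Z-crotyl geometry gives the 42,43-syn pair and the Ipc ligands of the (+)-α-pinene series direct attack to the si face, setting C42 and C43.

Step 14
Reactants: 29 (3R,4R,10R)-10-[(tert-butyldimethylsilyl)oxy]-3-methylundec-1-en-4-ol
Product: 30 (3R,4R,10R)-4,10-bis[(tert-butyldimethylsilyl)oxy]-3-methylundec-1-ene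
Conditions: TBSOTf, 2,6-lutidine, CH2Cl2, 0 °C
Reagents that add atoms: TBSOTf, CC(C)(C)[Si](C)(C)OS(=O)(=O)C(F)(F)F
Why: Silyl protection of the hindered secondary alcohol with the triflate.

Step 15
Reactants: 30 (3R,4R,10R)-4,10-bis[(tert-butyldimethylsilyl)oxy]-3-methylundec-1-ene
Product: 31 (2S,3R,9R)-3,9-bis[(tert-butyldimethylsilyl)oxy]-2-methyldecanal
Conditions: O3, CH2Cl2, −78 °C; PPh3
Reagents that add atoms: ozone, [O-][O+]=O
Why: Ozonolysis gives the C41 aldehyde, which is used at once so that C42 does not epimerise.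

Step 16
Reactants: 31 (2S,3R,9R)-3,9-bis[(tert-butyldimethylsilyl)oxy]-2-methyldecanal; 32 propargyl bromide
Product: 35 (4S,5R,6R,12R)-6,12-bis[(tert-butyldimethylsilyl)oxy]-5-methyltridec-1-yn-4-ol, via allenylmagnesium bromide 33 (not isolated), via B-allenyl-Ipc2-borane 34 (not isolated)
Conditions: 32, Mg, HgCl2 (cat.), Et2O, 0 °C; (−)-Ipc2BOMe, −78 → 25 °C; 31, −78 °C; NaOH, H2O2
Reagents that add atoms: none
Why: Brown asymmetric allenylboration (SE2′ through a cyclic transition state) gives the homopropargylic alcohol; si-face reagent control is matched with Felkin–Anh addition and sets C41 syn to the C42 methyl.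

Step 17
Reactants: 36 1-bromo-5-chloropentane; 8 (R)-epichlorohydrin
Product: 39 (R)-2-(6-chlorohexyl)oxirane, via 5-chloropentylmagnesium bromide 37 (not isolated), via dichloro alcohol 38 (not isolated)
Conditions: 36, Mg, THF, 0 °C; CuI (10 mol%), 8, −40 °C; then NaOH (aq), 25 °C
Reagents that add atoms: none
Why: Mg inserts selectively into C–Br; Cu-catalysed epoxide opening and Williamson closure follow, and C31 comes unchanged from 8.

Step 18
Reactants: 2 2-(tert-butyldimethylsilyl)-1,3-dithiane (two equivalents); 39 (R)-2-(6-chlorohexyl)oxirane; 8 (R)-epichlorohydrin; 40 (R)-2-{[(4-methoxybenzyl)oxy]methyl}oxirane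
Product: 46 C22–C37 bis-dithiane tris-TBS ether, via arm-Y lithium alkoxide 41 (not isolated), via chlorohydrin alkoxide 42 (not isolated), via C26–C27 epoxide 43 (not isolated), via arm-P lithium alkoxide 44 (not isolated), via C27 lithium alkoxide 45 (not isolated)
Conditions: 2, tBuLi, Et2O, −78 → −45 °C; 39, −25 °C; HMPA, 8, −78 → 0 °C; then adduct of lithiated 2 and 40 (second flask) by cannula, −78 → 0 °C; TBSCl, 25 °C
Reagents that add atoms: TBSCl, CC(C)(C)[Si](C)(C)Cl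
Why: The same multicomponent dithiane linchpin coupling with Brook rearrangement; C23, C27 and C31 come unchanged from 40, 8 and 39, the primary chloride is inert at these temperatures, and the last alkoxide is silylated in the pot.

Step 19
Reactants: 46 C22–C37 bis-dithiane tris-TBS ether
Product: 47 C22–C37 chloride
Conditions: Raney Ni (W-2), EtOH, 25 °C
Reagents that add atoms: none
Why: Mozingo-type hydrogenolysis of both dithianes to CH2 gives the all-(CH2)3-spaced 1,5-triol chain; silyl ethers, the PMB ether and the primary chloride are kept at room temperature.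

Step 20
Reactants: 35 (4S,5R,6R,12R)-6,12-bis[(tert-butyldimethylsilyl)oxy]-5-methyltridec-1-yn-4-ol; 47 C22–C37 chloride
Product: 48 C22–C50 alkynol
Conditions: 35, nBuLi (2.1 equiv), THF/DMPU, −78 → 0 °C; 47, NaI (20 mol%), 45 °C
Reagents that add atoms: none
Why: SN2 C-alkylation of the dilithio alkynol (the acetylide carbon far outpaces the alkoxide) with in-situ Finkelstein activation of the chloride forms C37–C38.

Step 21
Reactants: 48 C22–C50 alkynol; 49 propiolic acid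
Product: 50 C41 propiolate
Conditions: DCC, DMAP (cat.), CH2Cl2, −20 → 0 °C
Reagents that add atoms: none
Why: Steglich esterification of the only free hydroxyl installs C1–C3 without touching C41.

Step 22
Reactants: 21 (Z)-4-iodo C4–C18 alkene ketone; 50 C41 propiolate
Product: 51 C1–C50 enynoate ketone
Conditions: PdCl2(PPh3)2 (5 mol%), CuI (10 mol%), iPr2NEt, THF, 0 → 25 °C
Reagents that add atoms: none
Why: Sonogashira coupling forms C3–C4 with retention of the alkenyl iodide geometry, fixing 4Z.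

Step 23
Reactants: 51 C1–C50 enynoate ketone
Product: 52 (2Z,4Z,38Z)-dienoate PMB ether
Conditions: H2 (1 atm), Pd/CaCO3 poisoned with Pb(OAc)2, quinoline, EtOAc, 25 °C
Reagents that add atoms: none
Why: Lindlar-type syn semi-hydrogenation of both alkynes in one operation gives the 2Z and 38Z alkenes.

Step 24
Reactants: 52 (2Z,4Z,38Z)-dienoate PMB ether
Product: 53 C22 primary alcohol
Conditions: DDQ, CH2Cl2/pH 7 buffer, 0 °C
Reagents that add atoms: none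
Why: Oxidative PMB cleavage; the electron-poor dienoate, the isolated alkene and the silyl ethers are inert.

Step 25
Reactants: 53 C22 primary alcohol
Product: 54 C22 primary iodide
Conditions: I2, PPh3, imidazole, CH2Cl2, 0 → 25 °C
Reagents that add atoms: iodine, II
Why: Appel (Garegg–Samuelsson) iodination of the only free alcohol gives the radical precursor.

Step 26
Reactants: 55 ethyl (Z)-3-iodoacrylate
Product: 56 (Z)-3-iodoacrolein
Conditions: iBu2AlH (1.05 equiv), CH2Cl2, −78 °C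
Reagents that add atoms: none
Why: Half-reduction of the ester through the stable tetrahedral aluminate at −78 °C; the labile Z-aldehyde is used cold and at once.

Step 27
Reactants: 54 C22 primary iodide; 56 (Z)-3-iodoacrolein
Product: 58 syn-aldol adduct, via Z-enol borinate 57 (not isolated)
Conditions: (−)-Ipc2BOTf, iPr2NEt, CH2Cl2, −78 → 0 °C; 56, −78 → −20 °C; H2O2, MeOH, pH 7 buffer
Reagents that add atoms: none
Why: Paterson boron aldol: enolisation on the less hindered ethyl side gives the Z-enol borinate, the chair transition state gives 18,19-syn, and the Ipc ligands direct attack to the si face of the aldehyde, setting C18 and C19 and bringing in the Z-alkenyl iodide.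

Step 28
Reactants: 58 syn-aldol adduct
Product: 59 seco 17,19-diol
Conditions: Me4NBH(OAc)3, MeCN/AcOH (1:1), −30 °C
Reagents that add atoms: none
Why: Evans–Saksena reduction with intramolecular hydride delivery from the 19-O-borohydride sets C17 anti to C19.

Step 29
Reactants: 59 seco 17,19-diol
Product: 60 decakis-TBS macrolactone
Conditions: NiBr2(dme) (30 mol%), 4,4′-di-tert-butyl-2,2′-bipyridine, NaI, Mn powder, DMA, 40 °C, syringe-pump addition to 1 mM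
Reagents that add atoms: none
Why: Proposed new method: zerovalent nickel inserts into the Z-alkenyl iodide with retention, monovalent nickel abstracts iodine from the primary iodide to give the C22 radical (a β-silyloxy radical does not fragment, unlike the corresponding organozinc), the radical is captured at the alkenyl–nickel centre of the same molecule and trivalent nickel eliminates reductively, forming C21–C22 and the 42-membered ring without touching a stereocentre; the closest known reaction type is the intermolecular Ni-catalysed reductive cross-electrophile coupling of alkenyl halides with alkyl halides (Weix type), together with Ni-mediated reductive macrocyclisations.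

Step 30
Reactants: 60 decakis-TBS macrolactone
Product: 61 CNP0071908.2
Conditions: HF·pyridine, pyridine, THF, 0 → 25 °C
Reagents that add atoms: none
Why: Buffered fluoride-mediated global desilylation of the ten TBS ethers; the weakly acidic medium avoids acyl migration and dienoate isomerisation.

## Compound list

1 | 1,3-dithiane | C1CSCSC1 | starting material
2 | 2-(tert-butyldimethylsilyl)-1,3-dithiane | CC(C)(C)[Si](C)(C)C1SCCCS1 | intermediate
3 | (S)-epichlorohydrin | ClC[C@@H]1CO1 | starting material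
4 | vinylmagnesium bromide | C=C[Mg]Br | starting material
5 | (S)-1-chloropent-4-en-2-ol (chlorohydrin; C5–C8) | C=CC[C@H](O)CCl | intermediate
6 | (S)-2-allyloxirane (C5–C8; stereocentre C7) | C=CC[C@H]1CO1 | intermediate
7 | iodoethane | CCI | starting material
8 | (R)-epichlorohydrin | ClC[C@H]1CO1 | starting material
9 | 2-ethyl-1,3-dithiane | CCC1SCCCS1 | intermediate
10 | lithium (R)-1-chloro-3-(2-ethyl-1,3-dithian-2-yl)propan-2-olate | ClC[C@H]([O-])CC1(CC)SCCCS1.[Li+] | intermediate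
11 | (R)-2-ethyl-2-(oxiran-2-ylmethyl)-1,3-dithiane (C14–C18 and the C18 methyl; epoxide C14–C15; dithiane C17) | C1[C@H](O1)CC2(CC)SCCCS2 | intermediate
12 | arm-B lithium alkoxide: adduct of lithiated 2 and 11 (C13 silyl-dithiane; C15 alkoxide) | CC(C)(C)[Si](C)(C)C1(SCCCS1)C[C@H]([O-])CC2(CC)SCCCS2.[Li+] | intermediate
13 | C10–C18 lithium chlorohydrin alkoxide (10-chloro; 11-alkoxide; O15 TBS; dithianes at C13 and C17) | ClC[C@H]([O-])CC1(SCCCS1)C[C@H](O[Si](C)(C)C(C)(C)C)CC2(CC)SCCCS2.[Li+] | intermediate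
14 | C10–C18 epoxide (C10–C11 epoxide; O15 TBS; dithianes at C13 and C17) | C1[C@H](O1)CC2(SCCCS2)C[C@H](O[Si](C)(C)C(C)(C)C)CC3(CC)SCCCS3 | intermediate
15 | arm-A lithium alkoxide: adduct of lithiated 2 and 6 (C9 silyl-dithiane; C7 alkoxide) | CC(C)(C)[Si](C)(C)C1(SCCCS1)C[C@@H]([O-])CC=C.[Li+] | intermediate
16 | C5–C18 tris-dithiane alcohol (terminal alkene C5; O7 and O15 TBS; free 11-OH; dithianes at C9, C13, C17) | C=CC[C@H](O[Si](C)(C)C(C)(C)C)CC1(SCCCS1)C[C@H](O)CC2(SCCCS2)C[C@H](O[Si](C)(C)C(C)(C)C)CC3(CC)SCCCS3 | intermediate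
17 | C5–C18 9,13,17-triketone (O7 and O15 TBS; free 11-OH) | C=CC[C@H](O[Si](C)(C)C(C)(C)C)CC(=O)C[C@H](O)CC(=O)C[C@H](O[Si](C)(C)C(C)(C)C)CC(=O)CC | intermediate
18 | C5–C18 9,11,13-triol 17-ketone (all-anti 7,9,11,13,15; O7 and O15 TBS) | C=CC[C@H](O[Si](C)(C)C(C)(C)C)C[C@@H](O)C[C@H](O)C[C@@H](O)C[C@H](O[Si](C)(C)C(C)(C)C)CC(=O)CC | intermediate
19 | C5–C18 pentakis-TBS ether ketone (O7, O9, O11, O13, O15 TBS; terminal alkene; C17 ethyl ketone) | C=CC[C@H](O[Si](C)(C)C(C)(C)C)C[C@@H](O[Si](C)(C)C(C)(C)C)C[C@H](O[Si](C)(C)C(C)(C)C)C[C@@H](O[Si](C)(C)C(C)(C)C)C[C@H](O[Si](C)(C)C(C)(C)C)CC(=O)CC | intermediate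
20 | C5 aldehyde (C5–C18; pentakis-TBS; C17 ketone) | O=CC[C@H](O[Si](C)(C)C(C)(C)C)C[C@@H](O[Si](C)(C)C(C)(C)C)C[C@H](O[Si](C)(C)C(C)(C)C)C[C@@H](O[Si](C)(C)C(C)(C)C)C[C@H](O[Si](C)(C)C(C)(C)C)CC(=O)CC | intermediate
21 | (Z)-4-iodo C4–C18 alkene ketone (iodine on C4 cis to C6; pentakis-TBS; C17 ketone) | C/C(I)=C/C[C@H](O[Si](C)(C)C(C)(C)C)C[C@@H](O[Si](C)(C)C(C)(C)C)C[C@H](O[Si](C)(C)C(C)(C)C)C[C@@H](O[Si](C)(C)C(C)(C)C)C[C@H](O[Si](C)(C)C(C)(C)C)CC(=O)CC | intermediate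
22 | (R)-propylene oxide | C[C@@H]1CO1 | starting material
23 | but-3-enylmagnesium bromide | C=CCC[Mg]Br | starting material
24 | (R)-hept-6-en-2-ol | C=CCCC[C@@H](C)O | intermediate
25 | (R)-tert-butyl(hept-6-en-2-yloxy)dimethylsilane | C=CCCC[C@@H](C)O[Si](C)(C)C(C)(C)C | intermediate
26 | (R)-7-[(tert-butyldimethylsilyl)oxy]octanal (C43–C50) | O=CCCCCC[C@@H](C)O[Si](C)(C)C(C)(C)C | intermediate
27 | (Z)-but-2-ene | C/C=C\C | starting material
28 | (Z)-crotyldiisopinocampheylborane ((+)-α-pinene series) | C/C=C\CB([C@@H]1C[C@H]2C(C)(C)[C@H](C2)[C@H]1C)[C@@H]1C[C@H]2C(C)(C)[C@H](C2)[C@H]1C | intermediate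
29 | (3R,4R,10R)-10-[(tert-butyldimethylsilyl)oxy]-3-methylundec-1-en-4-ol | C=C[C@@H](C)[C@H](O)CCCCC[C@@H](C)O[Si](C)(C)C(C)(C)C | intermediate
30 | (3R,4R,10R)-4,10-bis[(tert-butyldimethylsilyl)oxy]-3-methylundec-1-ene | C=C[C@@H](C)[C@H](O[Si](C)(C)C(C)(C)C)CCCCC[C@@H](C)O[Si](C)(C)C(C)(C)C | intermediate
31 | (2S,3R,9R)-3,9-bis[(tert-butyldimethylsilyl)oxy]-2-methyldecanal (C41–C50) | O=C[C@@H](C)[C@H](O[Si](C)(C)C(C)(C)C)CCCCC[C@@H](C)O[Si](C)(C)C(C)(C)C | intermediate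
32 | propargyl bromide | C#CCBr | starting material
33 | allenylmagnesium bromide | C=C=C[Mg]Br | intermediate
34 | B-allenyldiisopinocampheylborane ((+)-α-pinene series) | C=C=CB([C@@H]1C[C@H]2C(C)(C)[C@H](C2)[C@H]1C)[C@@H]1C[C@H]2C(C)(C)[C@H](C2)[C@H]1C | intermediate
35 | (4S,5R,6R,12R)-6,12-bis[(tert-butyldimethylsilyl)oxy]-5-methyltridec-1-yn-4-ol (C38–C50) | C#CC[C@@H]([C@@H](C)[C@H](O[Si](C)(C)C(C)(C)C)CCCCC[C@@H](C)O[Si](C)(C)C(C)(C)C)O | intermediate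
36 | 1-bromo-5-chloropentane | ClCCCCCBr | starting material
37 | 5-chloropentylmagnesium bromide | ClCCCCC[Mg]Br | intermediate
38 | (R)-1,8-dichlorooctan-2-ol | ClC[C@H](O)CCCCCCCl | intermediate
39 | (R)-2-(6-chlorohexyl)oxirane (C30–C37) | C1[C@H](O1)CCCCCCCl | intermediate
40 | (R)-2-{[(4-methoxybenzyl)oxy]methyl}oxirane (C22–C24) | COc1ccc(COC[C@H]2CO2)cc1 | starting material
41 | arm-Y lithium alkoxide: adduct of lithiated 2 and 39 (C29 silyl-dithiane; C31 alkoxide) | CC(C)(C)[Si](C)(C)C1(SCCCS1)C[C@H]([O-])CCCCCCCl.[Li+] | intermediate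
42 | C26–C37 lithium chlorohydrin alkoxide (26-chloro; 27-alkoxide; C29 dithiane; O31 TBS) | ClC[C@H]([O-])CC1(SCCCS1)C[C@H](O[Si](C)(C)C(C)(C)C)CCCCCCCl.[Li+] | intermediate
43 | C26–C37 epoxide (C26–C27 epoxide; C29 dithiane; O31 TBS; 37-chloro) | C1[C@H](O1)CC2(SCCCS2)C[C@H](O[Si](C)(C)C(C)(C)C)CCCCCCCl | intermediate
44 | arm-P lithium alkoxide: adduct of lithiated 2 and 40 (C25 silyl-dithiane; C23 alkoxide; O22 PMB) | CC(C)(C)[Si](C)(C)C1(SCCCS1)C[C@@H]([O-])COCc2ccc(OC)cc2.[Li+] | intermediate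
45 | C22–C37 lithium C27-alkoxide (O22 PMB; O23 and O31 TBS; dithianes at C25 and C29) | COc1ccc(COC[C@H](O[Si](C)(C)C(C)(C)C)CC2(SCCCS2)C[C@H]([O-])CC3(SCCCS3)C[C@H](O[Si](C)(C)C(C)(C)C)CCCCCCCl)cc1.[Li+] | intermediate
46 | C22–C37 bis-dithiane tris-TBS ether (O22 PMB; O23, O27, O31 TBS; dithianes at C25 and C29; 37-chloro) | COc1ccc(COC[C@H](O[Si](C)(C)C(C)(C)C)CC2(SCCCS2)C[C@H](O[Si](C)(C)C(C)(C)C)CC3(SCCCS3)C[C@H](O[Si](C)(C)C(C)(C)C)CCCCCCCl)cc1 | intermediate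
47 | C22–C37 chloride (O22 PMB; O23, O27, O31 TBS) | COc1ccc(COC[C@H](O[Si](C)(C)C(C)(C)C)CCC[C@H](O[Si](C)(C)C(C)(C)C)CCC[C@H](O[Si](C)(C)C(C)(C)C)CCCCCCCl)cc1 | intermediate
48 | C22–C50 alkynol (C38–C39 alkyne; free 41-OH; O22 PMB; O23, O27, O31, O43, O49 TBS) | COc1ccc(COC[C@H](O[Si](C)(C)C(C)(C)C)CCC[C@H](O[Si](C)(C)C(C)(C)C)CCC[C@H](O[Si](C)(C)C(C)(C)C)CCCCCCC#CC[C@@H]([C@@H](C)[C@H](O[Si](C)(C)C(C)(C)C)CCCCC[C@@H](C)O[Si](C)(C)C(C)(C)C)O)cc1 | intermediate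
49 | propiolic acid | C#CC(=O)O | starting material
50 | C41 propiolate of 48 | COc1ccc(COC[C@H](O[Si](C)(C)C(C)(C)C)CCC[C@H](O[Si](C)(C)C(C)(C)C)CCC[C@H](O[Si](C)(C)C(C)(C)C)CCCCCCC#CC[C@@H]([C@@H](C)[C@H](O[Si](C)(C)C(C)(C)C)CCCCC[C@@H](C)O[Si](C)(C)C(C)(C)C)OC(=O)C#C)cc1 | intermediate
51 | C1–C50 enynoate ketone (C2–C3 and C38–C39 alkynes; 4Z alkene; C17 ethyl ketone; O22 PMB; ten TBS ethers) | COc1ccc(COC[C@H](O[Si](C)(C)C(C)(C)C)CCC[C@H](O[Si](C)(C)C(C)(C)C)CCC[C@H](O[Si](C)(C)C(C)(C)C)CCCCCCC#CC[C@@H]([C@@H](C)[C@H](O[Si](C)(C)C(C)(C)C)CCCCC[C@@H](C)O[Si](C)(C)C(C)(C)C)OC(=O)C#C/C(C)=C\C[C@H](O[Si](C)(C)C(C)(C)C)C[C@@H](O[Si](C)(C)C(C)(C)C)C[C@H](O[Si](C)(C)C(C)(C)C)C[C@@H](O[Si](C)(C)C(C)(C)C)C[C@H](O[Si](C)(C)C(C)(C)C)CC(=O)CC)cc1 | intermediate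
52 | (2Z,4Z,38Z)-dienoate PMB ether (C17 ethyl ketone; O22 PMB; ten TBS ethers) | COc1ccc(COC[C@H](O[Si](C)(C)C(C)(C)C)CCC[C@H](O[Si](C)(C)C(C)(C)C)CCC[C@H](O[Si](C)(C)C(C)(C)C)CCCCCC/C=C\C[C@@H]([C@@H](C)[C@H](O[Si](C)(C)C(C)(C)C)CCCCC[C@@H](C)O[Si](C)(C)C(C)(C)C)OC(=O)/C=C\C(C)=C/C[C@H](O[Si](C)(C)C(C)(C)C)C[C@@H](O[Si](C)(C)C(C)(C)C)C[C@H](O[Si](C)(C)C(C)(C)C)C[C@@H](O[Si](C)(C)C(C)(C)C)C[C@H](O[Si](C)(C)C(C)(C)C)CC(=O)CC)cc1 | intermediate
53 | C22 primary alcohol (seco ester; C17 ethyl ketone) | OC[C@H](O[Si](C)(C)C(C)(C)C)CCC[C@H](O[Si](C)(C)C(C)(C)C)CCC[C@H](O[Si](C)(C)C(C)(C)C)CCCCCC/C=C\C[C@@H]([C@@H](C)[C@H](O[Si](C)(C)C(C)(C)C)CCCCC[C@@H](C)O[Si](C)(C)C(C)(C)C)OC(=O)/C=C\C(C)=C/C[C@H](O[Si](C)(C)C(C)(C)C)C[C@@H](O[Si](C)(C)C(C)(C)C)C[C@H](O[Si](C)(C)C(C)(C)C)C[C@@H](O[Si](C)(C)C(C)(C)C)C[C@H](O[Si](C)(C)C(C)(C)C)CC(=O)CC | intermediate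
54 | C22 primary iodide (seco ester; C17 ethyl ketone) | IC[C@H](O[Si](C)(C)C(C)(C)C)CCC[C@H](O[Si](C)(C)C(C)(C)C)CCC[C@H](O[Si](C)(C)C(C)(C)C)CCCCCC/C=C\C[C@@H]([C@@H](C)[C@H](O[Si](C)(C)C(C)(C)C)CCCCC[C@@H](C)O[Si](C)(C)C(C)(C)C)OC(=O)/C=C\C(C)=C/C[C@H](O[Si](C)(C)C(C)(C)C)C[C@@H](O[Si](C)(C)C(C)(C)C)C[C@H](O[Si](C)(C)C(C)(C)C)C[C@@H](O[Si](C)(C)C(C)(C)C)C[C@H](O[Si](C)(C)C(C)(C)C)CC(=O)CC | intermediate
55 | ethyl (Z)-3-iodoacrylate | CCOC(=O)/C=C\I | starting material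
56 | (Z)-3-iodoacrolein | O=C/C=C\I | intermediate
57 | Z-enol diisopinocampheylborinate of 54 (C17–C18 enolate) | IC[C@H](O[Si](C)(C)C(C)(C)C)CCC[C@H](O[Si](C)(C)C(C)(C)C)CCC[C@H](O[Si](C)(C)C(C)(C)C)CCCCCC/C=C\C[C@@H]([C@@H](C)[C@H](O[Si](C)(C)C(C)(C)C)CCCCC[C@@H](C)O[Si](C)(C)C(C)(C)C)OC(=O)/C=C\C(C)=C/C[C@H](O[Si](C)(C)C(C)(C)C)C[C@@H](O[Si](C)(C)C(C)(C)C)C[C@H](O[Si](C)(C)C(C)(C)C)C[C@@H](O[Si](C)(C)C(C)(C)C)C[C@H](O[Si](C)(C)C(C)(C)C)C/C(OB([C@@H]1C[C@H]2C(C)(C)[C@H](C2)[C@H]1C)[C@@H]1C[C@H]2C(C)(C)[C@H](C2)[C@H]1C)=C/C | intermediate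
58 | syn-aldol adduct (C17 ketone; 18-methyl; 19-OH; Z-alkenyl iodide at C21; C22 iodide) | IC[C@H](O[Si](C)(C)C(C)(C)C)CCC[C@H](O[Si](C)(C)C(C)(C)C)CCC[C@H](O[Si](C)(C)C(C)(C)C)CCCCCC/C=C\C[C@@H]([C@@H](C)[C@H](O[Si](C)(C)C(C)(C)C)CCCCC[C@@H](C)O[Si](C)(C)C(C)(C)C)OC(=O)/C=C\C(C)=C/C[C@H](O[Si](C)(C)C(C)(C)C)C[C@@H](O[Si](C)(C)C(C)(C)C)C[C@H](O[Si](C)(C)C(C)(C)C)C[C@@H](O[Si](C)(C)C(C)(C)C)C[C@H](O[Si](C)(C)C(C)(C)C)CC(=O)[C@@H](C)[C@H](O)/C=C\I | intermediate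
59 | seco 17,19-diol (Z-alkenyl iodide at C21; C22 iodide; ten TBS ethers) | IC[C@H](O[Si](C)(C)C(C)(C)C)CCC[C@H](O[Si](C)(C)C(C)(C)C)CCC[C@H](O[Si](C)(C)C(C)(C)C)CCCCCC/C=C\C[C@@H]([C@@H](C)[C@H](O[Si](C)(C)C(C)(C)C)CCCCC[C@@H](C)O[Si](C)(C)C(C)(C)C)OC(=O)/C=C\C(C)=C/C[C@H](O[Si](C)(C)C(C)(C)C)C[C@@H](O[Si](C)(C)C(C)(C)C)C[C@H](O[Si](C)(C)C(C)(C)C)C[C@@H](O[Si](C)(C)C(C)(C)C)C[C@H](O[Si](C)(C)C(C)(C)C)C[C@@H](O)[C@@H](C)[C@H](O)/C=C\I | intermediate
60 | decakis-TBS macrolactone (TBS on O7, O9, O11, O13, O15, O23, O27, O31, O43, O49; free 17-OH and 19-OH) | CC1=C/C[C@H](O[Si](C)(C)C(C)(C)C)C[C@@H](O[Si](C)(C)C(C)(C)C)C[C@H](O[Si](C)(C)C(C)(C)C)C[C@@H](O[Si](C)(C)C(C)(C)C)C[C@H](O[Si](C)(C)C(C)(C)C)C[C@@H](O)[C@@H](C)[C@H](O)/C=C\C[C@H](O[Si](C)(C)C(C)(C)C)CCC[C@H](O[Si](C)(C)C(C)(C)C)CCC[C@H](O[Si](C)(C)C(C)(C)C)CCCCCC/C=C\C[C@@H]([C@@H](C)[C@H](O[Si](C)(C)C(C)(C)C)CCCCC[C@@H](C)O[Si](C)(C)C(C)(C)C)OC(=O)/C=C\1 | intermediate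
61 | CNP0071908.2 | CC1=C/C[C@H](O)C[C@@H](O)C[C@H](O)C[C@@H](O)C[C@H](O)C[C@@H](O)[C@@H](C)[C@H](O)/C=C\C[C@H](O)CCC[C@H](O)CCC[C@H](O)CCCCCC/C=C\C[C@@H]([C@@H](C)[C@H](O)CCCCC[C@@H](C)O)OC(=O)/C=C\1 | target

## Step count and risk

Total step count: 30. Longest linear sequence: 17 steps (steps 10–16, 20–25, 27–30).

The three steps most likely to fail:

Step 29 (radical ring closure). Oligomerisation or reduction of the primary iodide may win over closure of the 42-membered ring. The fallback sets out from 54 and keeps the radical bond formation but makes it intermolecular. Compound 54 is coupled with (Z)-3-iodoprop-2-en-1-ol under the same NiBr2(dme)/bipyridine/Mn conditions at normal concentration to give the Z-allylic alcohol F1. MnO2 oxidises it to the Z-enal F2. The ring is then closed at C18–C19 by an intramolecular (−)-Ipc2BOTf/iPr2NEt aldol reaction at high dilution, giving the macrocyclic β-hydroxy ketone F3. Me4NBH(OAc)3 reduction brings the route back at 60.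

Step 27 (boron aldol with the labile Z-iodoacrolein on the full seco ketone). Isomerisation of 56 or poor enolisation regioselectivity may erode the result. The fallback sets out from 54 and uses the robust 3-(trimethylsilyl)propynal in the same Ipc2B aldol to give the propargylic aldol F4. Me4NBH(OAc)3 reduction gives the anti-diol F5. N-iodosuccinimide with AgNO3 converts the silylalkyne into the iodoalkyne diol F6. Diimide (2-nitrobenzenesulfonyl hydrazide, Et3N) reduces the iodoalkyne cis, and the route is rejoined at 59.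

Step 22 (Sonogashira coupling of the terminal propiolate). Alkynoate decomposition or homocoupling is the concern, and the diene would then be made without an alkyne at C2–C3. The fallback sets out from 48, which is semi-hydrogenated (H2, Pd/CaCO3 poisoned with Pb(OAc)2) to the Z-alkenol F7. Propiolic acid 49 is hydrostannylated (Bu3SnH, cat. AIBN) to (Z)-3-(tributylstannyl)acrylic acid F8. Steglich esterification of F7 with F8 gives the stannyl acrylate F9. A Stille–Liebeskind coupling of F9 with 21, mediated by copper thiophene-2-carboxylate (CuO2CC4H3S), forms C3–C4 with retention at both alkenes and returns to the route at 52.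

## Further compounds

F1 | step 29 | Z-allylic alcohol (C19 primary alcohol; 20Z alkene; C17 ethyl ketone; seco ester) | OC/C=C\C[C@H](O[Si](C)(C)C(C)(C)C)CCC[C@H](O[Si](C)(C)C(C)(C)C)CCC[C@H](O[Si](C)(C)C(C)(C)C)CCCCCC/C=C\C[C@@H]([C@@H](C)[C@H](O[Si](C)(C)C(C)(C)C)CCCCC[C@@H](C)O[Si](C)(C)C(C)(C)C)OC(=O)/C=C\C(C)=C/C[C@H](O[Si](C)(C)C(C)(C)C)C[C@@H](O[Si](C)(C)C(C)(C)C)C[C@H](O[Si](C)(C)C(C)(C)C)C[C@@H](O[Si](C)(C)C(C)(C)C)C[C@H](O[Si](C)(C)C(C)(C)C)CC(=O)CC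
F2 | step 29 | Z-enal (C19 aldehyde; 20Z alkene; C17 ethyl ketone; seco ester) | O=C/C=C\C[C@H](O[Si](C)(C)C(C)(C)C)CCC[C@H](O[Si](C)(C)C(C)(C)C)CCC[C@H](O[Si](C)(C)C(C)(C)C)CCCCCC/C=C\C[C@@H]([C@@H](C)[C@H](O[Si](C)(C)C(C)(C)C)CCCCC[C@@H](C)O[Si](C)(C)C(C)(C)C)OC(=O)/C=C\C(C)=C/C[C@H](O[Si](C)(C)C(C)(C)C)C[C@@H](O[Si](C)(C)C(C)(C)C)C[C@H](O[Si](C)(C)C(C)(C)C)C[C@@H](O[Si](C)(C)C(C)(C)C)C[C@H](O[Si](C)(C)C(C)(C)C)CC(=O)CC
F3 | step 29 | macrocyclic β-hydroxy ketone (C17 ketone; free 19-OH; ten TBS ethers) | CC1=C/C[C@H](O[Si](C)(C)C(C)(C)C)C[C@@H](O[Si](C)(C)C(C)(C)C)C[C@H](O[Si](C)(C)C(C)(C)C)C[C@@H](O[Si](C)(C)C(C)(C)C)C[C@H](O[Si](C)(C)C(C)(C)C)CC(=O)[C@@H](C)[C@H](O)/C=C\C[C@H](O[Si](C)(C)C(C)(C)C)CCC[C@H](O[Si](C)(C)C(C)(C)C)CCC[C@H](O[Si](C)(C)C(C)(C)C)CCCCCC/C=C\C[C@@H]([C@@H](C)[C@H](O[Si](C)(C)C(C)(C)C)CCCCC[C@@H](C)O[Si](C)(C)C(C)(C)C)OC(=O)/C=C\1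
F4 | step 27 | propargylic aldol (C17 ketone; 19-OH; C20–C21 trimethylsilylalkyne; C22 iodide) | IC[C@H](O[Si](C)(C)C(C)(C)C)CCC[C@H](O[Si](C)(C)C(C)(C)C)CCC[C@H](O[Si](C)(C)C(C)(C)C)CCCCCC/C=C\C[C@@H]([C@@H](C)[C@H](O[Si](C)(C)C(C)(C)C)CCCCC[C@@H](C)O[Si](C)(C)C(C)(C)C)OC(=O)/C=C\C(C)=C/C[C@H](O[Si](C)(C)C(C)(C)C)C[C@@H](O[Si](C)(C)C(C)(C)C)C[C@H](O[Si](C)(C)C(C)(C)C)C[C@@H](O[Si](C)(C)C(C)(C)C)C[C@H](O[Si](C)(C)C(C)(C)C)CC(=O)[C@@H](C)[C@H](O)C#C[Si](C)(C)C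
F5 | step 27 | anti-diol (17-OH; 19-OH; C20–C21 trimethylsilylalkyne; C22 iodide) | IC[C@H](O[Si](C)(C)C(C)(C)C)CCC[C@H](O[Si](C)(C)C(C)(C)C)CCC[C@H](O[Si](C)(C)C(C)(C)C)CCCCCC/C=C\C[C@@H]([C@@H](C)[C@H](O[Si](C)(C)C(C)(C)C)CCCCC[C@@H](C)O[Si](C)(C)C(C)(C)C)OC(=O)/C=C\C(C)=C/C[C@H](O[Si](C)(C)C(C)(C)C)C[C@@H](O[Si](C)(C)C(C)(C)C)C[C@H](O[Si](C)(C)C(C)(C)C)C[C@@H](O[Si](C)(C)C(C)(C)C)C[C@H](O[Si](C)(C)C(C)(C)C)C[C@@H](O)[C@@H](C)[C@H](O)C#C[Si](C)(C)C
F6 | step 27 | iodoalkyne diol (17-OH; 19-OH; C20–C21 iodoalkyne; C22 iodide) | IC[C@H](O[Si](C)(C)C(C)(C)C)CCC[C@H](O[Si](C)(C)C(C)(C)C)CCC[C@H](O[Si](C)(C)C(C)(C)C)CCCCCC/C=C\C[C@@H]([C@@H](C)[C@H](O[Si](C)(C)C(C)(C)C)CCCCC[C@@H](C)O[Si](C)(C)C(C)(C)C)OC(=O)/C=C\C(C)=C/C[C@H](O[Si](C)(C)C(C)(C)C)C[C@@H](O[Si](C)(C)C(C)(C)C)C[C@H](O[Si](C)(C)C(C)(C)C)C[C@@H](O[Si](C)(C)C(C)(C)C)C[C@H](O[Si](C)(C)C(C)(C)C)C[C@@H](O)[C@@H](C)[C@H](O)C#CI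
F7 | step 22 | C22–C50 Z-alkenol (38Z alkene; free 41-OH; O22 PMB; five TBS ethers) | COc1ccc(COC[C@H](O[Si](C)(C)C(C)(C)C)CCC[C@H](O[Si](C)(C)C(C)(C)C)CCC[C@H](O[Si](C)(C)C(C)(C)C)CCCCCC/C=C\C[C@@H]([C@@H](C)[C@H](O[Si](C)(C)C(C)(C)C)CCCCC[C@@H](C)O[Si](C)(C)C(C)(C)C)O)cc1
F8 | step 22 | (Z)-3-(tributylstannyl)acrylic acid | OC(=O)/C=C\[Sn](CCCC)(CCCC)CCCC
F9 | step 22 | C41 (Z)-3-(tributylstannyl)acrylate of F7 | COc1ccc(COC[C@H](O[Si](C)(C)C(C)(C)C)CCC[C@H](O[Si](C)(C)C(C)(C)C)CCC[C@H](O[Si](C)(C)C(C)(C)C)CCCCCC/C=C\C[C@@H]([C@@H](C)[C@H](O[Si](C)(C)C(C)(C)C)CCCCC[C@@H](C)O[Si](C)(C)C(C)(C)C)OC(=O)/C=C\[Sn](CCCC)(CCCC)CCCC)cc1
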